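**Retrosynthetic overview**

1. Target 21 ⇐ dibenzyl ether 20 by hydrogenolysis of the two aryl benzyl ethers.
2. The strategy rests on ring B (C8, C7, O2, C9', C8'): the tertiary C8–OH sits next to the benzylic C7–O2 bond, so 20 ⇐ C7/C8 aryl epoxide 19 opened at C7 by the C9' hydroxyl ⇐ (E)-arylidene tetrahydrofuran 18 (ring B formed last).
3. 18 ⇐ diol 16 (ring A closed at O1–C9 by Mitsunobu etherification) ⇐ (E)-α-arylidene lactone 15 ⇐ lactone 12 + aldehyde 3 (aldol condensation makes C7=C8).
4. 12 ⇐ trans aryl paraconic acid 10 ⇐ auxiliary-controlled syn aldol and lactonisation of succinate imide 6 with aldehyde 3 (C7'–C8' bond; C7' and C8' set).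
5. Ring order: γ-lactone, then ring A as the cyclic ether, then ring B.

Key step: step 12

Assumption on the chemistry: the L-fructose-derived epoxidation ketone (mirror image of the usual D-fructose-derived catalyst, prepared from L-sorbose) is taken as available. By the spiro transition-state rule the D-series ketone would put oxygen on the wrong face of 18. Lignan numbering is used: C7/C7' benzylic, C8 carbinol, C8' CH, C9/C9' the OCH2 carbons. The β face of ring A carries H-8' and the C7' aryl; the α face carries the C9' arm.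

**Route**

Step 1
Reactants: 1 syringaldehyde; 2 benzyl bromide
Product: 3 4-(benzyloxy)-3,5-dimethoxybenzaldehyde
Conditions: K2CO3, DMF, 60 °C
Reagents that add atoms: benzyl bromide (compound 2), BrCc1ccccc1
Why: Williamson etherification of the phenoxide with the benzylic bromide; the aldehyde is inert to carbonate.

Step 2
Reactants: 4 (S)-4-benzyloxazolidin-2-one; 5 methyl 4-chloro-4-oxobutanoate
Product: 6 methyl 4-[(4S)-4-benzyl-2-oxooxazolidin-3-yl]-4-oxobutanoate
Conditions: n-BuLi, THF, −78 °C; then 5, −78 → 0 °C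
Reagents that add atoms: none
Why: N-acylation of the lithiated oxazolidinone by the acid chloride, which is far more electrophilic than the methyl ester.

Step 3
Reactants: 6 succinate imide; 3 4-(benzyloxy)-3,5-dimethoxybenzaldehyde
Product: 8 (4S)-4-benzyl-3-{[(2S,3S)-2-(4-benzyloxy-3,5-dimethoxyphenyl)-5-oxooxolan-3-yl]carbonyl}oxazolidin-2-one (trans lactone imide), via syn-aldol adduct 7 (not isolated)
Conditions: Bu2BOTf, iPr2NEt, CH2Cl2, 0 °C; 3, −78 → 0 °C; pH 7 buffer, MeOH, H2O2; PPTS (cat.), CH2Cl2, rt if lactonisation is incomplete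
Reagents that add atoms: none
Why: Evans syn aldol through the dibutylboron Z-enolate of the imide (enolised in preference to the ester) and a chair transition state shielded by the auxiliary benzyl group should set C8' and C7' as the (3S,4S) syn adduct 7, whose γ-hydroxy ester lactonises to the 2,3-trans lactone.

Step 4
Reactants: 8 trans lactone imide
Product: 10 (2S,3S)-2-(4-benzyloxy-3,5-dimethoxyphenyl)-5-oxooxolane-3-carboxylic acid, via peroxy acid 9 (not isolated)
Conditions: LiOH, H2O2, THF/H2O, 0 °C; Na2SO3; HCl to pH 2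
Reagents that add atoms: hydrogen peroxide, OO
Why: Hydroperoxide cleavage of the N-acyl oxazolidinone at the exocyclic carbonyl, sulfite reduction of the peracid, and acidification (which re-closes any opened lactone) should free the acid without touching the trans stereocentres.

Step 5
Reactants: 10 lactone acid
Product: 11 (4R,5S)-5-(4-benzyloxy-3,5-dimethoxyphenyl)-4-(hydroxymethyl)oxolan-2-one
Conditions: BH3·SMe2, THF, 0 °C → rt; MeOH, then aqueous work-up
Reagents that add atoms: none
Why: Chemoselective borane reduction, since a carboxylic acid is reduced through its acyloxyborane much faster than a γ-lactone.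

Step 6
Reactants: 11 hydroxymethyl lactone
Product: 12 (4R,5S)-5-(4-benzyloxy-3,5-dimethoxyphenyl)-4-[(tert-butyldiphenylsilyloxy)methyl]oxolan-2-one
Conditions: TBDPSCl, imidazole, DMF, rt
Reagents that add atoms: tert-butyl(chloro)diphenylsilane, CC(C)(C)[Si](Cl)(c1ccccc1)c1ccccc1
Why: Silylation of the primary alcohol, which blocks alkoxide-driven translactonisation in the enolate step to come.

Step 7
Reactants: 12 silyl ether lactone; 3 4-(benzyloxy)-3,5-dimethoxybenzaldehyde
Product: 13 (3R,4R,5S)-3-[(4-benzyloxy-3,5-dimethoxyphenyl)(hydroxy)methyl]-5-(4-benzyloxy-3,5-dimethoxyphenyl)-4-[(tert-butyldiphenylsilyloxy)methyl]oxolan-2-one (both carbinol epimers)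
Conditions: LiN(iPr)2 (LDA), THF, −78 °C; 3; NH4Cl quench at −78 °C
Reagents that add atoms: none
Why: Aldol addition of the lithium lactone enolate, which should attack the aldehyde trans to the C8' substituent; the carbinol configuration is irrelevant because both epimers converge in step 8.

Step 8
Reactants: 13 β-hydroxy lactone
Product: 15 (3E,4R,5S)-3-(4-benzyloxy-3,5-dimethoxybenzylidene)-5-(4-benzyloxy-3,5-dimethoxyphenyl)-4-[(tert-butyldiphenylsilyloxy)methyl]oxolan-2-one, via mesylate 14 (not isolated)
Conditions: MsCl, Et3N, CH2Cl2, 0 °C; then DBU, 0 °C → rt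
Reagents that add atoms: none
Why: Mesylation and E1cB elimination through the lactone enolate should give the thermodynamically preferred (E)-arylidene lactone, with the aryl anti to the carbonyl and syn to C8'.

Step 9
Reactants: 15 (E)-arylidene lactone
Product: 16 (1S,2R,3E)-1-(4-benzyloxy-3,5-dimethoxyphenyl)-3-(4-benzyloxy-3,5-dimethoxybenzylidene)-2-[(tert-butyldiphenylsilyloxy)methyl]butane-1,4-diol
Conditions: iBu2AlH (DIBAL, excess), CH2Cl2, −78 → 0 °C; aq. KNaC4H4O6
Reagents that add atoms: none
Why: 1,2-Reduction of the unsaturated lactone through the lactol and hydroxy enal to the allylic alcohol, leaving the alkene geometry, both stereocentres, and the silyl and benzyl ethers untouched.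

Step 10
Reactants: 16 ene-diol
Product: 17 tert-butyl{[(2S,3R,4E)-4-(4-benzyloxy-3,5-dimethoxybenzylidene)-2-(4-benzyloxy-3,5-dimethoxyphenyl)oxolan-3-yl]methoxy}diphenylsilane
Conditions: PPh3, DIAD, THF, 0 °C → rt
Reagents that add atoms: none
Why: Mitsunobu cyclodehydration, in which the oxyphosphonium forms at the unhindered primary allylic hydroxyl and is displaced by the C7' hydroxyl in a 5-exo-tet SN2 closure of ring A; the C7'–O bond is not broken, so C7' is retained.

Step 11
Reactants: 17 silyl ether
Product: 18 [(2S,3R,4E)-4-(4-benzyloxy-3,5-dimethoxybenzylidene)-2-(4-benzyloxy-3,5-dimethoxyphenyl)oxolan-3-yl]methanol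
Conditions: Bu4NF, THF, 0 °C → rt
Reagents that add atoms: none
Why: Fluoride-driven desilylation frees the C9' hydroxyl; nothing else in the molecule is fluoride- or base-labile.

Step 12
Reactants: 18 (E)-arylidene tetrahydrofuran alcohol
Product: 20 dibenzyl ether of 8-hydroxysyringaresinol (7R,7'S,8S,8'R), via spiro-epoxide 19 (not isolated)
Conditions: L-fructose-derived Shi ketone (30 mol%), KHSO5 (as Oxone, 2KHSO5·KHSO4·K2SO4), K2CO3, Bu4NHSO4, MeCN–(MeO)2CH2–aq. Na2B4O7 buffer (pH 10.5), 0 °C; then PPTS (cat.), CH2Cl2, 0 °C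
Reagents that add atoms: potassium peroxymonosulfate, [K+].OOS(=O)(=O)[O-]
Why: The dioxirane generated from the ketone and KHSO5 should transfer oxygen to the (E)-trisubstituted styrene through the spiro transition state; the L-series ketone (the D-series gives R at the ArCH carbon of E-aryl alkenes) should deliver it to the β face, anti to the adjacent C9' arm, giving the (7S,8S)-epoxide 19. The C9' hydroxyl, held on the α face beneath C7, should then open the aryl-stabilised C7–O bond with inversion, the closest known reaction type being asymmetric dioxirane epoxidation of a styrene followed by benzylic opening of the aryl epoxide by a pendant alcohol. This closes ring B (C8, C7, O2, C9', C8') cis-fused to ring A in a 5-endo epoxide opening, preferred over the 4-exo oxetane closure at C8 because positive charge builds at the benzylic carbon. C8 is set by the face of oxygen transfer (catalyst control reinforced by the C8' substituent), and C7 by anti opening of the epoxide derived from the (E)-alkene, which places the aryl exo. The step needs β-face epoxidation and attack at C7 with inversion; the first is secured by the choice of catalyst enantiomer, the second by benzylic activation, the short tether, and a buffered medium with only a mild PPTS finish so that the benzylic ethers do not equilibrate. An α-face epoxide cannot close (it would require a trans-fused bicycle), so a facial error should cost material but not give a C8 epimer of 20.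

Step 13
Reactants: 20 dibenzyl ether
Product: 21 8-hydroxysyringaresinol (7R,7'S,8S,8'R)
Conditions: H2 (1 atm), Pd/C (10%), EtOAc, rt, stopped at full conversion
Reagents that add atoms: none
Why: Catalytic hydrogenolysis of the two aryl benzyl ethers, which under neutral conditions at atmospheric pressure should be much faster than cleavage of the hindered dialkyl benzylic C–O bonds of rings A and B.

**Compound list**

1 | syringaldehyde | COc1cc(C=O)cc(OC)c1O | starting material
2 | benzyl bromide | BrCc1ccccc1 | starting material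
3 | 4-(benzyloxy)-3,5-dimethoxybenzaldehyde | COc1cc(C=O)cc(OC)c1OCc1ccccc1 | intermediate
4 | (S)-4-benzyloxazolidin-2-one | O=C1N[C@@H](Cc2ccccc2)CO1 | starting material
5 | methyl 4-chloro-4-oxobutanoate | COC(=O)CCC(Cl)=O | starting material
6 | methyl 4-[(4S)-4-benzyl-2-oxooxazolidin-3-yl]-4-oxobutanoate | COC(=O)CCC(=O)N1[C@@H](Cc2ccccc2)COC1=O | intermediate
7 | methyl (3S,4S)-3-{[(4S)-4-benzyl-2-oxooxazolidin-3-yl]carbonyl}-4-(4-benzyloxy-3,5-dimethoxyphenyl)-4-hydroxybutanoate (syn aldol, not isolated) | COC(=O)C[C@H](C(=O)N1[C@@H](Cc2ccccc2)COC1=O)[C@H](O)c1cc(OC)c(OCc2ccccc2)c(OC)c1 | intermediate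
8 | (4S)-4-benzyl-3-{[(2S,3S)-2-(4-benzyloxy-3,5-dimethoxyphenyl)-5-oxooxolan-3-yl]carbonyl}oxazolidin-2-one | COc1cc([C@H]2OC(=O)C[C@@H]2C(=O)N2[C@@H](Cc3ccccc3)COC2=O)cc(OC)c1OCc1ccccc1 | intermediate
9 | (2S,3S)-2-(4-benzyloxy-3,5-dimethoxyphenyl)-5-oxooxolane-3-carboperoxoic acid (not isolated) | COc1cc([C@H]2OC(=O)C[C@@H]2C(=O)OO)cc(OC)c1OCc1ccccc1 | intermediate
10 | (2S,3S)-2-(4-benzyloxy-3,5-dimethoxyphenyl)-5-oxooxolane-3-carboxylic acid | COc1cc([C@H]2OC(=O)C[C@@H]2C(=O)O)cc(OC)c1OCc1ccccc1 | intermediate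
11 | (4R,5S)-5-(4-benzyloxy-3,5-dimethoxyphenyl)-4-(hydroxymethyl)oxolan-2-one | COc1cc([C@H]2OC(=O)C[C@@H]2CO)cc(OC)c1OCc1ccccc1 | intermediate
12 | (4R,5S)-5-(4-benzyloxy-3,5-dimethoxyphenyl)-4-[(tert-butyldiphenylsilyloxy)methyl]oxolan-2-one | COc1cc([C@H]2OC(=O)C[C@@H]2CO[Si](c5ccccc5)(c5ccccc5)C(C)(C)C)cc(OC)c1OCc1ccccc1 | intermediate
13 | (3R,4R,5S)-3-[(4-benzyloxy-3,5-dimethoxyphenyl)(hydroxy)methyl]-5-(4-benzyloxy-3,5-dimethoxyphenyl)-4-[(tert-butyldiphenylsilyloxy)methyl]oxolan-2-one (carbinol epimers) | COc1cc([C@H]2OC(=O)[C@@H](C(O)c3cc(OC)c(OCc4ccccc4)c(OC)c3)[C@@H]2CO[Si](c5ccccc5)(c5ccccc5)C(C)(C)C)cc(OC)c1OCc1ccccc1 | intermediate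
14 | methanesulfonate of 13 at the benzylic carbinol (not isolated) | COc1cc([C@H]2OC(=O)[C@@H](C(OS(C)(=O)=O)c3cc(OC)c(OCc4ccccc4)c(OC)c3)[C@@H]2CO[Si](c5ccccc5)(c5ccccc5)C(C)(C)C)cc(OC)c1OCc1ccccc1 | intermediate
15 | (3E,4R,5S)-3-(4-benzyloxy-3,5-dimethoxybenzylidene)-5-(4-benzyloxy-3,5-dimethoxyphenyl)-4-[(tert-butyldiphenylsilyloxy)methyl]oxolan-2-one | COc1cc([C@H]2OC(=O)/C(=C/c3cc(OC)c(OCc4ccccc4)c(OC)c3)[C@@H]2CO[Si](c5ccccc5)(c5ccccc5)C(C)(C)C)cc(OC)c1OCc1ccccc1 | intermediate
16 | (1S,2R,3E)-1-(4-benzyloxy-3,5-dimethoxyphenyl)-3-(4-benzyloxy-3,5-dimethoxybenzylidene)-2-[(tert-butyldiphenylsilyloxy)methyl]butane-1,4-diol | OC/C(=C/c1cc(OC)c(OCc2ccccc2)c(OC)c1)[C@H](CO[Si](c1ccccc1)(c1ccccc1)C(C)(C)C)[C@H](O)c1cc(OC)c(OCc2ccccc2)c(OC)c1 | intermediate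
17 | tert-butyl{[(2S,3R,4E)-4-(4-benzyloxy-3,5-dimethoxybenzylidene)-2-(4-benzyloxy-3,5-dimethoxyphenyl)oxolan-3-yl]methoxy}diphenylsilane | COc1cc([C@H]2OC/C(=C/c3cc(OC)c(OCc4ccccc4)c(OC)c3)[C@@H]2CO[Si](c5ccccc5)(c5ccccc5)C(C)(C)C)cc(OC)c1OCc1ccccc1 | intermediate
18 | [(2S,3R,4E)-4-(4-benzyloxy-3,5-dimethoxybenzylidene)-2-(4-benzyloxy-3,5-dimethoxyphenyl)oxolan-3-yl]methanol (key-step precursor) | COc1cc([C@H]2OC/C(=C/c3cc(OC)c(OCc4ccccc4)c(OC)c3)[C@@H]2CO)cc(OC)c1OCc1ccccc1 | intermediate
19 | (7S,8S)-7,8-epoxide of 18, oxygen on the β face of ring A (not isolated) | COc1cc([C@H]2OC[C@@]3(O[C@H]3c4cc(OC)c(OCc5ccccc5)c(OC)c4)[C@@H]2CO)cc(OC)c1OCc1ccccc1 | intermediate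
20 | dibenzyl ether of 8-hydroxysyringaresinol (7R,7'S,8S,8'R; cis-fused, both aryls exo) | COc1cc([C@H]2OC[C@]3(O)[C@@H](c4cc(OC)c(OCc5ccccc5)c(OC)c4)OC[C@H]23)cc(OC)c1OCc1ccccc1 | intermediate
21 | 8-hydroxysyringaresinol (7R,7'S,8S,8'R) | COc1cc([C@H]2OC[C@]3(O)[C@@H](c4cc(OC)c(O)c(OC)c4)OC[C@H]23)cc(OC)c1O | target

**Step count**

Total steps: 13. Longest linear sequence: 12 steps (step 1 or step 2, then steps 3 to 13).

**Steps most likely to fail**

Step 12. Oxygen transfer may go to the α face, or the ionising aryl epoxide may rearrange (ring expansion by alkyl shift) or be hydrolysed before the C9' hydroxyl captures C7. The fallback sets out from 17 and replaces oxygen-atom transfer by syn-dihydroxylation. OsO4 (cat.) with N-methylmorpholine N-oxide in acetone/water, with (DHQ)2PHAL added if the substrate bias is insufficient, should add both oxygens anti to the bulky silyloxymethyl arm and give the (7S,8S)-7,8-diol silyl ether F1. Bu4NF should then free the triol F2. Catalytic camphorsulfonic acid in CH2Cl2 at 0 °C should ionise the secondary benzylic C7 hydroxyl, and the C9' hydroxyl should capture the cation on the α face with the aryl taking the exo position, which closes ring B. The fallback comes back to the route at 20.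

Step 10. The betaine may activate the benzylic C7' hydroxyl instead of the primary allylic one (inversion or ionisation at C7'), or closure may occur with allylic transposition at C7. The fallback sets out from 15 and keeps the ring intact instead of opening and re-closing it. iBu2AlH (1.1 equiv) in toluene at −78 °C should stop at the lactol F3 (anomer mixture). Ionic hydrogenation with Et3SiH and BF3·OEt2 in CH2Cl2 at −78 °C should then reduce the conjugated oxocarbenium ion at C9. The fallback comes back to the route at 17.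

Step 8. Elimination may give incomplete (E)-selectivity, or the base may move the exocyclic double bond into the ring and erase C8'. The fallback sets out from 12 and builds the alkene by olefination instead of aldol dehydration. LiN(iPr)2 (2.2 equiv) and diethyl chlorophosphate should give, through the enol phosphate and a 1,3-phosphorus shift, the α-(diethoxyphosphoryl) lactone F4. Horner–Wadsworth–Emmons reaction of F4 with aldehyde 3 (NaH, THF, 0 °C) should give the (E)-arylidene lactone under non-equilibrating conditions. The fallback comes back to the route at 15.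

**Further compounds**

F1 | step 12 | (7S,8S)-7,8-diol of 17 (silyl ether retained) | COc1cc([C@H]2OC[C@](O)([C@@H](O)c3cc(OC)c(OCc4ccccc4)c(OC)c3)[C@@H]2CO[Si](c5ccccc5)(c5ccccc5)C(C)(C)C)cc(OC)c1OCc1ccccc1
F2 | step 12 | (7S,8S)-7,8,9'-triol (desilylated F1) | COc1cc([C@H]2OC[C@](O)([C@@H](O)c3cc(OC)c(OCc4ccccc4)c(OC)c3)[C@@H]2CO)cc(OC)c1OCc1ccccc1
F3 | step 10 | lactol of 15 (anomer mixture) | COc1cc([C@H]2OC(O)/C(=C/c3cc(OC)c(OCc4ccccc4)c(OC)c3)[C@@H]2CO[Si](c5ccccc5)(c5ccccc5)C(C)(C)C)cc(OC)c1OCc1ccccc1
F4 | step 8 | α-(diethoxyphosphoryl) derivative of lactone 12 (C3 epimers) | COc1cc([C@H]2OC(=O)C(P(=O)(OCC)OCC)[C@@H]2CO[Si](c5ccccc5)(c5ccccc5)C(C)(C)C)cc(OC)c1OCc1ccccc1
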